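The cycloheptane is closed last by an intramolecular samarium diiodide pinacol coupling that joins two carbonyl carbons of like polarity, C1 of a cyclopentanone and C10 of a methyl ketone. In one operation it forms the C1–C10 bond and both tertiary carbinols, exploiting the cis-1,10-diol that spans the ring-fusion carbon C1 and the methyl-bearing C10 of the seven-membered ring (C1, C5, C6, C7, C8, C9, C10). The precursor is a 2-substituted 3-methylenecyclopentanone whose C5 side chain carries C6 as a PMB-protected carbinol, the C7 isopropyl centre, a C9 silyl ether and the C10 acetyl group; C9 directs C10, and the samarium bridge relays this to C1.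

Key step: step 11

Remark (numbering): atoms are numbered as in the guaiane skeleton: C1 ring-fusion carbinol, C2, C3, C4 (=C15H2), C5 ring-fusion CH, C6 ketone, C7 isopropyl, C8, C9 ester, C10 methyl carbinol (C14 methyl). In this numbering the target is (1R,5S,7R,9R,10S).

Step 1
Reactants: 1 3-methylbutanal (isovaleraldehyde); 2 but-3-en-2-one (methyl vinyl ketone)
Product: 3 (R)-2-isopropyl-5-oxohexanal
Conditions: (R)-2-(methoxydiphenylmethyl)pyrrolidine (5 mol %), ethyl 3,4-dihydroxybenzoate (20 mol %), neat, 4 °C
Reagents that add atoms: none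
Why: Enamine-catalysed asymmetric Michael addition of an aldehyde to an enone: the E-enamine of 1 formed with the (R)-diarylprolinol ether should be attacked by the enone on the face away from the methoxydiphenylmethyl group, which sets C7 as R; the keto aldehyde is used without delay.

Step 2
Reactants: 4 3-methylcyclopent-2-en-1-one
Product: 5 3-(bromomethyl)cyclopent-2-en-1-one
Conditions: NBS, AIBN (cat.), PhCF3, 80 °C
Reagents that add atoms: N-bromosuccinimide, O=C1CCC(=O)N1Br
Why: Wohl–Ziegler allylic bromination: hydrogen abstraction from the γ-methyl group gives a dienoyl-stabilised radical that should be trapped at the exocyclic carbon, installing the C15 leaving group for the later allylmetal.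

Step 3
Reactants: 5 3-(bromomethyl)cyclopent-2-en-1-one
Product: 6 (S)-3-(bromomethyl)cyclopent-2-en-1-ol
Conditions: (R)-2-methyl-CBS-oxazaborolidine (20 mol %), catecholborane, toluene, −78 °C; aqueous work-up
Reagents that add atoms: none
Why: Corey–Bakshi–Shibata reduction: with the enone alkene as the large group, the (R)-oxazaborolidine should deliver hydride 1,2 to the face that gives the S carbinol at C1, a temporary stereocentre whose only task is to control C5.

Step 4
Reactants: 6 (S)-3-(bromomethyl)cyclopent-2-en-1-ol
Product: 7 (S)-{[3-(bromomethyl)cyclopent-2-en-1-yl]oxy}(tert-butyl)dimethylsilane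
Conditions: TBSOTf, 2,6-lutidine, CH2Cl2, −78 °C
Reagents that add atoms: tert-butyldimethylsilyl triflate, CC(C)(C)[Si](C)(C)OS(=O)(=O)C(F)(F)F
Why: Silyl ether formation with the triflate and a non-nucleophilic base, chosen so that the allylic bromide is not displaced; the stereocentre is untouched.

Step 5
Reactants: 7 (S)-{[3-(bromomethyl)cyclopent-2-en-1-yl]oxy}(tert-butyl)dimethylsilane; 3 (R)-2-isopropyl-5-oxohexanal
Product: 8 (5R,6S)-6-[(1R,5S)-5-(tert-butyldimethylsilyloxy)-2-methylenecyclopentyl]-6-hydroxy-5-isopropylhexan-2-one
Conditions: CrCl2 (4 equiv), THF, 0 °C to rt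
Reagents that add atoms: none
Why: Nozaki–Hiyama–Kishi allylation: the allylchromium(III) species should add only to the aldehyde (the methyl ketone is inert) through a chair transition state at its γ-carbon C5, on the ring face opposite the neighbouring silyloxy group (C5–C6 bond trans to C1–O) and in the anti, Felkin-matched sense at C6, while the allylic transposition creates the C4=C15 methylene; C6 is oxidised later, so a minor C6 epimer would converge.

Step 6
Reactants: 8 (5R,6S)-6-[(1R,5S)-5-(tert-butyldimethylsilyloxy)-2-methylenecyclopentyl]-6-hydroxy-5-isopropylhexan-2-one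
Product: 9 the C6 4-methoxybenzyl (PMB) ether of 8 (all stereocentres as in 8)
Conditions: 2-(4-methoxybenzyloxy)-4-methylquinoline, MeOTf, MgO, PhCF3, 0 °C to rt
Reagents that add atoms: 2-(4-methoxybenzyloxy)-4-methylquinoline, COc1ccc(COc2cc(C)c3ccccc3n2)cc1
Why: Neutral PMB transfer from the N-methylated 2-benzyloxyquinolinium salt (SN1-type O-alkylation), which should protect the hindered C6 hydroxyl without acid- or base-induced hemiketal or aldol chemistry of the δ-hydroxy ketone; no stereocentre is formed.

Step 7
Reactants: 9 the C6 PMB ether of 8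
Product: 11 9 carrying an additional (R)-hydroxyl at C3 of the hexan-2-one chain (guaiane C9), via α-anilinooxy ketone 10 (not isolated)
Conditions: L-proline (30 mol %), PhNO (slow addition), DMSO, rt; then CuSO4·5H2O (30 mol %), MeOH, 0 °C
Reagents that add atoms: nitrosobenzene, O=Nc1ccccc1
Why: Proline-catalysed α-aminoxylation (O-selective nitroso aldol): the more substituted enamine of the methyl ketone should attack the nitroso oxygen on the face dictated by the L-proline carboxylic acid, setting C9 as R under catalyst control, and copper(II) then cleaves the N–O bond to the free α-hydroxy ketone.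

Step 8
Reactants: 11 the C9 α-hydroxy ketone
Product: 12 the C9 tert-butyldiphenylsilyl (TBDPS) ether of 11
Conditions: TBDPSCl, imidazole, DMF, rt
Reagents that add atoms: tert-butyl(chloro)diphenylsilane, CC(C)(C)[Si](Cl)(c1ccccc1)c1ccccc1
Why: Silylation of the secondary α-hydroxy ketone, giving an α-oxygen substituent that is bulky, non-chelating and a poor leaving group for the later electron-transfer step; no stereocentre is formed.

Step 9
Reactants: 12 the C9 TBDPS ether
Product: 13 12 with the C1 hydroxyl free (cyclopentanol)
Conditions: CSA (10 mol %), MeOH/CH2Cl2, 0 °C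
Reagents that add atoms: none
Why: Acid-catalysed methanolysis, in which the secondary TBS ether should be cleaved much faster than the TBDPS ether while the PMB ether is inert; no stereocentre is affected.

Step 10
Reactants: 13 the C1 cyclopentanol
Product: 14 the diketone: 2-substituted 3-methylenecyclopentanone with the C10 methyl ketone
Conditions: DMP, pyridine, CH2Cl2, 0 °C
Reagents that add atoms: none
Why: Dess–Martin oxidation of the secondary alcohol under pyridine buffering, mild enough that the β,γ-unsaturated ketone should neither epimerise at C5 nor move its double bond into conjugation; the temporary C1 stereocentre is removed and 14 is used at once.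

Step 11
Reactants: 14 the diketone
Product: 15 6-(4-methoxybenzyloxy)-9-(tert-butyldiphenylsilyloxy)guai-4(15)-ene-1,10-diol (cis-1,10-diol; H-5 trans to 1-OH; 9-O trans to 10-OH; 6-O cis to H-5)
Conditions: SmI2 (3 equiv), t-BuOH (2 equiv), THF, −78 to −20 °C, 0.005 M, slow addition of 14
Reagents that add atoms: none
Why: Single-electron transfer from SmI2 to one ketone gives a samarium(III) ketyl that adds to the second, samarium-bound carbonyl, and a second electron and protonation give the diol; this is the intramolecular ketone–ketone pinacol coupling, for which seven-membered closures to cis-diols are known. The only ring closed is the cycloheptane, by 7-exo-trig attack that forms the C1–C10 bond between two formerly electrophilic carbons. The two new tertiary hydroxyls should be cis because both oxygens are held on samarium(III) in the bond-forming event. C10 is controlled by the adjacent C9 centre: the new C10–O bond should come out anti to the bulky, non-chelating C9 silyloxy group (the usual outcome with α-oxygenated carbonyl partners), and the samarium bridge relays this to C1, which places C10 on the cyclopentanone face opposite the C5–C6 bond (trans ring fusion). The step needs facial selectivity at both carbonyls and chemoselectivity over α-C–O cleavage and simple reduction; the preset C5 and C9 centres, the poor leaving-group ability of the silyloxy group, low temperature, high dilution and the absence of HMPA should secure them.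

Step 12
Reactants: 15 the bicyclic diol
Product: 16 6-(4-methoxybenzyloxy)guai-4(15)-ene-1,9,10-triol (stereocentres as in 15)
Conditions: TBAF, THF, 0 to 40 °C
Reagents that add atoms: none
Why: Fluoride-induced desilylation, which frees the only secondary hydroxyl while the two tertiary hydroxyls and the PMB ether stay; no stereocentre is affected.

Step 13
Reactants: 16 the triol; 17 angelic acid [(Z)-2-methylbut-2-enoic acid]
Product: 18 the C9 angelate of 16
Conditions: 17, 2,4,6-trichlorobenzoyl chloride, Et3N, toluene, rt; then 16, 80 °C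
Reagents that add atoms: none
Why: Yamaguchi-type esterification through the preformed mixed anhydride without DMAP, conditions under which the Z double bond should be kept, and only the secondary C9 hydroxyl is acylated because the C1 and C10 hydroxyls are tertiary.

Step 14
Reactants: 18 the C9 angelate
Product: 19 18 with the C6 hydroxyl free
Conditions: DDQ, CH2Cl2/pH 7 buffer, 0 °C
Reagents that add atoms: none
Why: Oxidative cleavage of the PMB ether by DDQ in the presence of water (hydride abstraction, hemiacetal collapse), which should leave the alkenes, the ester and the tertiary diol untouched.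

Step 15
Reactants: 19 the C6 alcohol
Product: 20 (1R,5S,7R,9R,10S)-1,10-dihydroxy-6-oxoguai-4(15)-en-9-yl (Z)-2-methylbut-2-enoate (target)
Conditions: (COCl)2, DMSO, CH2Cl2, −78 °C; i-Pr2NEt, −78 to −30 °C; pH 7 buffer quench
Reagents that add atoms: none
Why: Swern oxidation of the only secondary alcohol at low temperature with a hindered amine, which avoids glycol cleavage of the ditertiary diol and should not epimerise C5 or C7 or isomerise the β,γ-alkene; the C6 stereocentre is removed.

Compound list
1 | 3-methylbutanal (isovaleraldehyde) | CC(C)CC=O | starting material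
2 | but-3-en-2-one (methyl vinyl ketone) | CC(=O)C=C | starting material
3 | (R)-2-isopropyl-5-oxohexanal | O=C[C@@H](C(C)C)CCC(C)=O | intermediate
4 | 3-methylcyclopent-2-en-1-one | CC1=CC(=O)CC1 | starting material
5 | 3-(bromomethyl)cyclopent-2-en-1-one | BrCC1=CC(=O)CC1 | intermediate
6 | (S)-3-(bromomethyl)cyclopent-2-en-1-ol | BrCC1=C[C@@H](O)CC1 | intermediate
7 | (S)-{[3-(bromomethyl)cyclopent-2-en-1-yl]oxy}(tert-butyl)dimethylsilane | BrCC1=C[C@@H](O[Si](C)(C)C(C)(C)C)CC1 | intermediate
8 | (5R,6S)-6-[(1R,5S)-5-(tert-butyldimethylsilyloxy)-2-methylenecyclopentyl]-6-hydroxy-5-isopropylhexan-2-one | CC(=O)CC[C@H](C(C)C)[C@H](O)[C@H]1C(=C)CC[C@@H]1O[Si](C)(C)C(C)(C)C | intermediate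
9 | C6 4-methoxybenzyl ether of 8 | CC(=O)CC[C@H](C(C)C)[C@H](OCc2ccc(OC)cc2)[C@H]1C(=C)CC[C@@H]1O[Si](C)(C)C(C)(C)C | intermediate
10 | α-anilinooxy ketone: 9 with (R)-PhNH–O at guaiane C9 | CC(=O)[C@H](ONc2ccccc2)C[C@H](C(C)C)[C@H](OCc2ccc(OC)cc2)[C@H]1C(=C)CC[C@@H]1O[Si](C)(C)C(C)(C)C | intermediate
11 | α-hydroxy ketone: 9 with (R)-OH at guaiane C9 | CC(=O)[C@H](O)C[C@H](C(C)C)[C@H](OCc2ccc(OC)cc2)[C@H]1C(=C)CC[C@@H]1O[Si](C)(C)C(C)(C)C | intermediate
12 | C9 tert-butyldiphenylsilyl ether of 11 | CC(=O)[C@H](O[Si](c2ccccc2)(c2ccccc2)C(C)(C)C)C[C@H](C(C)C)[C@H](OCc2ccc(OC)cc2)[C@H]1C(=C)CC[C@@H]1O[Si](C)(C)C(C)(C)C | intermediate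
13 | 12 with free C1 hydroxyl (cyclopentanol) | CC(=O)[C@H](O[Si](c2ccccc2)(c2ccccc2)C(C)(C)C)C[C@H](C(C)C)[C@H](OCc2ccc(OC)cc2)[C@H]1C(=C)CC[C@@H]1O | intermediate
14 | diketone: 2-substituted 3-methylenecyclopentanone bearing the C10 methyl ketone | CC(=O)[C@H](O[Si](c2ccccc2)(c2ccccc2)C(C)(C)C)C[C@H](C(C)C)[C@H](OCc2ccc(OC)cc2)[C@H]1C(=C)CCC1=O | intermediate
15 | 6-(4-methoxybenzyloxy)-9-(tert-butyldiphenylsilyloxy)guai-4(15)-ene-1,10-diol, cis-1,10-diol, trans-fused | C=C1CC[C@@]2(O)[C@H]1[C@@H](OCc3ccc(OC)cc3)[C@@H](C(C)C)C[C@@H](O[Si](c3ccccc3)(c3ccccc3)C(C)(C)C)[C@]2(C)O | intermediate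
16 | 6-(4-methoxybenzyloxy)guai-4(15)-ene-1,9,10-triol | C=C1CC[C@@]2(O)[C@H]1[C@@H](OCc3ccc(OC)cc3)[C@@H](C(C)C)C[C@@H](O)[C@]2(C)O | intermediate
17 | angelic acid, (Z)-2-methylbut-2-enoic acid | C/C=C(/C)C(=O)O | starting material
18 | C9 angelate of 16 | C=C1CC[C@@]2(O)[C@H]1[C@@H](OCc3ccc(OC)cc3)[C@@H](C(C)C)C[C@@H](OC(=O)/C(C)=C\C)[C@]2(C)O | intermediate
19 | 18 with free C6 hydroxyl | C=C1CC[C@@]2(O)[C@H]1[C@@H](O)[C@@H](C(C)C)C[C@@H](OC(=O)/C(C)=C\C)[C@]2(C)O | intermediate
20 | (1R,5S,7R,9R,10S)-1,10-dihydroxy-6-oxoguai-4(15)-en-9-yl (Z)-2-methylbut-2-enoate | C=C1CC[C@@]2(O)[C@H]1C(=O)[C@@H](C(C)C)C[C@@H](OC(=O)/C(C)=C\C)[C@]2(C)O | target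

Total step count: 15. Longest linear sequence: 14 steps (4 to 20, steps 2–15).

Steps most likely to fail

1. Step 11 (pinacol closure). The ketyl may close on the cyclopentanone face syn to the C5 side chain and give the cis ring fusion, because allylic strain with the exocyclic methylene holds that chain pseudo-axial; the α-silyloxy group may also be lost reductively before the C–C bond forms. The fallback makes the C1–C10 bond intermolecularly and closes the ring by olefin metathesis; it sets out from bromide 7 and rejoins the route at 18.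
   - NHK coupling of 7 (CrCl2, THF) with (R)-2-isopropylpent-4-enal F1, made from 1 by organocatalytic SOMO α-allylation with allyltrimethylsilane, would give homoallylic alcohol F2.
   - PMB protection as in step 6 would give the PMB ether F3, TBS removal as in step 9 the cyclopentanol F4, and oxidation as in step 10 the cyclopentanone F5.
   - Isopropenylmagnesium bromide/CeCl3 should add to F5 anti to the C5 chain and give the tertiary allylic alcohol F6 with the trans relationship.
   - Ring-closing metathesis (second-generation ruthenium benzylidene catalyst, CH2Cl2, 40 °C) between the allyl and isopropenyl groups would close the cycloheptene F7 (C9=C10).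
   - VO(acac)2/t-BuOOH epoxidation directed by the C1 hydroxyl would give the epoxy alcohol F8.
   - Ti(OiPr)4-mediated opening of F8 at C9 by angelic acid 17, with inversion, should give 18; steps 14 and 15 follow.

2. Step 7 (α-hydroxylation). Enamine formation at the hindered, advanced methyl ketone may be slow, so that nitrosobenzene is consumed by self-condensation, or oxygenation may occur at the methyl group. The fallback sets out from 9 and returns at 11. The ketone is converted into its thermodynamic (Z)-trimethylsilyl enol ether F9 (TMSCl, NaI, Et3N, MeCN). This electron-rich alkene is then oxidised by Shi epoxidation (D-fructose-derived ketone, Oxone, buffered MeCN/dimethoxymethane, 0 °C) with mild acidic work-up, which should deliver the 9R α-hydroxy ketone 11 and leave the 1,1-disubstituted exocyclic alkene alone.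

3. Step 13 (angeloylation). Acylation of the hindered C9 hydroxyl next to the quaternary C10 may be slow, and the forcing conditions may isomerise the Z acyl unit to the E (tiglate) isomer. The fallback sets out from 16 and returns at 18. The alcohol is first esterified with the more reactive saturated 2-[bis(2,2,2-trifluoroethoxy)phosphoryl]propanoic acid (DCC, DMAP, CH2Cl2) to give the phosphonate ester F10. The Z-trisubstituted alkene is then built on the substrate by Still–Gennari olefination with acetaldehyde (excess KHMDS, 18-crown-6, THF, −78 °C), which should give angelate 18.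

Further compounds
F1 | step 11 | (R)-2-isopropylpent-4-enal | O=C[C@@H](C(C)C)CC=C
F2 | step 11 | NHK adduct: (1S)-1-[(1R,5S)-5-(tert-butyldimethylsilyloxy)-2-methylenecyclopentyl]-2-isopropylpent-4-en-1-ol with 7R (guaiane numbering) | C=CC[C@H](C(C)C)[C@H](O)[C@H]1C(=C)CC[C@@H]1O[Si](C)(C)C(C)(C)C
F3 | step 11 | C6 4-methoxybenzyl ether of F2 | C=CC[C@H](C(C)C)[C@H](OCc2ccc(OC)cc2)[C@H]1C(=C)CC[C@@H]1O[Si](C)(C)C(C)(C)C
F4 | step 11 | F3 with free C1 hydroxyl | C=CC[C@H](C(C)C)[C@H](OCc2ccc(OC)cc2)[C@H]1C(=C)CC[C@@H]1O
F5 | step 11 | 2-substituted 3-methylenecyclopentanone from F4 | C=CC[C@H](C(C)C)[C@H](OCc2ccc(OC)cc2)[C@H]1C(=C)CCC1=O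
F6 | step 11 | 1-isopropenyl cyclopentanol, hydroxyl cis to the C5 side chain | C=CC[C@H](C(C)C)[C@H](OCc2ccc(OC)cc2)[C@H]1C(=C)CC[C@]1(O)C(C)=C
F7 | step 11 | 6-(4-methoxybenzyloxy)guaia-4(15),9-dien-1-ol, trans-fused | C=C1CC[C@@]2(O)[C@H]1[C@@H](OCc3ccc(OC)cc3)[C@@H](C(C)C)CC=C2C
F8 | step 11 | 9,10-epoxide of F7, epoxide oxygen cis to 1-OH | C=C1CC[C@@]2(O)[C@H]1[C@@H](OCc3ccc(OC)cc3)[C@@H](C(C)C)C[C@@H]4O[C@]24C
F9 | step 7 | (Z)-trimethylsilyl enol ether of 9 (C9=C10) | C/C(O[Si](C)(C)C)=C/C[C@H](C(C)C)[C@H](OCc2ccc(OC)cc2)[C@H]1C(=C)CC[C@@H]1O[Si](C)(C)C(C)(C)C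
F10 | step 13 | C9 2-[bis(2,2,2-trifluoroethoxy)phosphoryl]propanoate of 16 (epimers at the phosphonate carbon) | C=C1CC[C@@]2(O)[C@H]1[C@@H](OCc3ccc(OC)cc3)[C@@H](C(C)C)C[C@@H](OC(=O)C(C)P(=O)(OCC(F)(F)F)OCC(F)(F)F)[C@]2(C)O
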